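**Plan**

- Retrosynthetic cuts, in order: the acetyl C–O bond; the masks on the two phenols and the formyl group; the bond from the benzylic CH2 (C-1 of the tridecyl chain) to the oxygen-bearing C-2; the aryl–CH2 bond; one aryl C–O bond para to the phenol already present.
- Enabling feature: C-2 is an sp3 CH that carries one oxygen and sits between the benzylic CH2 on the pentasubstituted benzene ring and the undecyl chain. Its C–O bond can be read as a former C–B bond and C-2 as a chiral α-oxy carbenoid, so a boronate that holds ArCH2 on boron joins the two carbons by a 1,2-shift.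
- Forward: no ring is built. The benzene ring is bought with CHO, Br, OH and OMe in place, receives its fourth oxygen, is masked, and C–Br is turned into C–CH2–Bpin; the C12 ester is then joined, and acetylation and one acid step finish.
- Stereochemistry: the only stereocentre comes from (−)-sparteine-directed removal of the pro-S hydrogen of the OCH2 group of the dodecyl ester; retention (borylation), inversion (1,2-shift) and retention (oxidation) give (R).
- Helpers: boron and the triisopropylbenzoate group leave in the key step; the dioxolane and the MOM groups leave in the last step.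

Key step: step 6

Remark: the reagents named under Conditions are taken as purchased; 1, 9 and 10 are the starting materials.

**Step 1**
Reactants: 1 2-bromo-3-hydroxy-4-methoxybenzaldehyde
Product: 3 2-bromo-3,6-dihydroxy-4-methoxybenzaldehyde, via aryl sulfate 2 (not isolated)
Conditions: K2S2O8, aq. KOH, 0 → 20 °C; then aq. HCl, 80 °C
Reagents that add atoms: potassium persulfate, [K+].[K+].[O-]S(=O)(=O)OOS(=O)(=O)[O-]
Why: Elbs persulfate oxidation, in which the phenoxide attacks the peroxide oxygen through the ring carbon para to O−, the only free ortho or para position (Br and OMe block both ortho sites), and acid hydrolysis of the sulfate should give the hydroquinone with the aldehyde intact.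

**Step 2**
Reactants: 3 2-bromo-3,6-dihydroxy-4-methoxybenzaldehyde
Product: 4 2-bromo-4-methoxy-3,6-bis(methoxymethoxy)benzaldehyde
Conditions: MOMCl, i-Pr2NEt, CH2Cl2, 0 °C → rt, under argon
Reagents that add atoms: chloromethyl methyl ether, COCCl
Why: O-alkylation of both phenols (Williamson-type ether synthesis) should give the bis-MOM ether, which is stable to the organolithiums, base and peroxide of steps 4 and 6 and falls in the final acid step.

**Step 3**
Reactants: 4 2-bromo-4-methoxy-3,6-bis(methoxymethoxy)benzaldehyde
Product: 5 2-[2-bromo-4-methoxy-3,6-bis(methoxymethoxy)phenyl]-1,3-dioxolane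
Conditions: TMSOCH2CH2OTMS, TMSOTf (cat.), CH2Cl2, −78 → −20 °C; pyridine quench
Reagents that add atoms: 1,2-bis(trimethylsilyloxy)ethane, C[Si](C)(C)OCCO[Si](C)(C)C
Why: Silyl triflate-catalysed aprotic acetalisation is driven by formation of hexamethyldisiloxane and should mask the hindered aldehyde against organolithiums, while catalytic acid at low temperature spares the aryl MOM ethers.

**Step 4**
Reactants: 5 2-[2-bromo-4-methoxy-3,6-bis(methoxymethoxy)phenyl]-1,3-dioxolane
Product: 8 2-{[2-(1,3-dioxolan-2-yl)-5-methoxy-3,6-bis(methoxymethoxy)phenyl]methyl}-4,4,5,5-tetramethyl-1,3,2-dioxaborolane, via aryllithium 6 (not isolated), via chloromethyl boronate complex 7 (not isolated)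
Conditions: n-BuLi, THF, −78 °C; ClCH2Bpin, −78 °C → rt
Reagents that add atoms: 2-(chloromethyl)-4,4,5,5-tetramethyl-1,3,2-dioxaborolane, ClCB1OC(C)(C)C(C)(C)O1
Why: Bromine–lithium exchange at −78 °C outruns ortho-lithiation and attack on the acetals, and the aryllithium adds to boron to give a boronate that on warming undergoes 1,2-aryl shift with loss of chloride (Matteson-type homologation), which places the benzylic CH2 on boron.

**Step 5**
Reactants: 9 1-bromododecane; 10 2,4,6-triisopropylbenzoic acid
Product: 11 dodecyl 2,4,6-triisopropylbenzoate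
Conditions: K2CO3, DMF, 60 °C
Reagents that add atoms: none
Why: SN2 O-alkylation of the carboxylate avoids attack at the shielded acyl carbon and should give the hindered ester, whose carbonyl is inert to s-BuLi and directs α-lithiation.

**Step 6**
Reactants: 11 dodecyl 2,4,6-triisopropylbenzoate; 8 2-{[2-(1,3-dioxolan-2-yl)-5-methoxy-3,6-bis(methoxymethoxy)phenyl]methyl}-4,4,5,5-tetramethyl-1,3,2-dioxaborolane
Product: 15 (2R)-1-[2-(1,3-dioxolan-2-yl)-5-methoxy-3,6-bis(methoxymethoxy)phenyl]tridecan-2-ol, via lithiated ester 12 (not isolated), via boronate complex 13 (not isolated), via secondary boronic ester 14 (not isolated)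
Conditions: s-BuLi, (−)-sparteine, Et2O, −78 °C; then 8, −78 → 35 °C; then NaOH, H2O2, THF/H2O, 0 °C → rt
Reagents that add atoms: hydrogen peroxide, OO
Why: s-BuLi·(−)-sparteine removes the pro-S hydrogen of the OCH2 group of 11 to give the configurationally stable (S)-α-lithio ester 12, which adds to boron of 8 with retention to give boronate 13; on warming, the ArCH2 group shifts from boron to carbon anti to the departing triisopropylbenzoate (inversion), which forms the CH2–CH bond in (R)-14, and oxidation with retention turns C–B into C–OH. The closest known reaction type is the lithiation–borylation of primary alkyl 2,4,6-triisopropylbenzoates with primary pinacol boronic esters, a Matteson-type 1,2-metallate rearrangement. The step closes no ring. The one new stereocentre is under reagent control by (−)-sparteine in the deprotonation and is carried over stereospecifically (retention, inversion, retention) to the (R)-carbinol. The selectivity needed is addition of 12 to boron in preference to removal of an acidic ArCH2–B proton or attack on an acetal, and migration of carbon in preference to a pinacol oxygen; the unhindered primary boron centre, −78 °C, the good carboxylate leaving group and the organolithium-inert dioxolane and MOM groups should secure this.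

**Step 7**
Reactants: 15 (2R)-1-[2-(1,3-dioxolan-2-yl)-5-methoxy-3,6-bis(methoxymethoxy)phenyl]tridecan-2-ol
Product: 16 (2R)-1-[2-(1,3-dioxolan-2-yl)-5-methoxy-3,6-bis(methoxymethoxy)phenyl]tridecan-2-yl acetate
Conditions: Ac2O, pyridine, DMAP (cat.), CH2Cl2, 0 °C → rt
Reagents that add atoms: acetic anhydride, CC(=O)OC(C)=O
Why: DMAP-catalysed acylation takes place at oxygen only, so the C–O bond and the (R) configuration are untouched, and the acetal and MOM groups are stable to the basic medium.

**Step 8**
Reactants: 16 (2R)-1-[2-(1,3-dioxolan-2-yl)-5-methoxy-3,6-bis(methoxymethoxy)phenyl]tridecan-2-yl acetate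
Product: 17 (2R)-1-(2-formyl-3,6-dihydroxy-5-methoxyphenyl)tridecan-2-yl acetate
Conditions: TFA, H2O (few equiv), CH2Cl2, 0 °C → rt
Reagents that add atoms: water, O
Why: Acid-catalysed hydrolysis should cleave the two aryl MOM acetals and the dioxolane in one operation (the formyl oxygen comes from water), while the secondary acetate is stable to TFA with little water and the stereocentre is not involved.

**Compound list**

1 | 2-bromo-3-hydroxy-4-methoxybenzaldehyde | O=Cc1ccc(OC)c(O)c1Br | starting material
2 | potassium 3-bromo-2-formyl-4-hydroxy-5-methoxyphenyl sulfate | [K+].[O-]S(=O)(=O)Oc1cc(OC)c(O)c(Br)c1C=O | intermediate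
3 | 2-bromo-3,6-dihydroxy-4-methoxybenzaldehyde | O=Cc1c(O)cc(OC)c(O)c1Br | intermediate
4 | 2-bromo-4-methoxy-3,6-bis(methoxymethoxy)benzaldehyde | O=Cc1c(OCOC)cc(OC)c(OCOC)c1Br | intermediate
5 | 2-[2-bromo-4-methoxy-3,6-bis(methoxymethoxy)phenyl]-1,3-dioxolane | COCOc1cc(OC)c(OCOC)c(Br)c1C1OCCO1 | intermediate
6 | [2-(1,3-dioxolan-2-yl)-5-methoxy-3,6-bis(methoxymethoxy)phenyl]lithium | COCOc1cc(OC)c(OCOC)c([Li])c1C1OCCO1 | intermediate
7 | lithium (chloromethyl)[2-(1,3-dioxolan-2-yl)-5-methoxy-3,6-bis(methoxymethoxy)phenyl](pinacolato)borate | [Li+].COCOc1cc(OC)c(OCOC)c(c1C1OCCO1)[B-]1(CCl)OC(C)(C)C(C)(C)O1 | intermediate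
8 | 2-{[2-(1,3-dioxolan-2-yl)-5-methoxy-3,6-bis(methoxymethoxy)phenyl]methyl}-4,4,5,5-tetramethyl-1,3,2-dioxaborolane | COCOc1cc(OC)c(OCOC)c(CB2OC(C)(C)C(C)(C)O2)c1C1OCCO1 | intermediate
9 | 1-bromododecane | CCCCCCCCCCCCBr | starting material
10 | 2,4,6-triisopropylbenzoic acid | CC(C)c1cc(C(C)C)c(C(=O)O)c(C(C)C)c1 | starting material
11 | dodecyl 2,4,6-triisopropylbenzoate | CCCCCCCCCCCCOC(=O)c1c(C(C)C)cc(C(C)C)cc1C(C)C | intermediate
12 | (1S)-1-lithiododecyl 2,4,6-triisopropylbenzoate, formed as its (−)-sparteine complex | CCCCCCCCCCC[C@H]([Li])OC(=O)c1c(C(C)C)cc(C(C)C)cc1C(C)C | intermediate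
13 | lithium {[2-(1,3-dioxolan-2-yl)-5-methoxy-3,6-bis(methoxymethoxy)phenyl]methyl}{(1S)-1-[(2,4,6-triisopropylbenzoyl)oxy]dodecyl}(pinacolato)borate | [Li+].CCCCCCCCCCC[C@H]([B-]1(Cc2c(OCOC)c(OC)cc(OCOC)c2C2OCCO2)OC(C)(C)C(C)(C)O1)OC(=O)c1c(C(C)C)cc(C(C)C)cc1C(C)C | intermediate
14 | 2-{(2R)-1-[2-(1,3-dioxolan-2-yl)-5-methoxy-3,6-bis(methoxymethoxy)phenyl]tridecan-2-yl}-4,4,5,5-tetramethyl-1,3,2-dioxaborolane | CCCCCCCCCCC[C@H](Cc1c(OCOC)c(OC)cc(OCOC)c1C1OCCO1)B1OC(C)(C)C(C)(C)O1 | intermediate
15 | (2R)-1-[2-(1,3-dioxolan-2-yl)-5-methoxy-3,6-bis(methoxymethoxy)phenyl]tridecan-2-ol | CCCCCCCCCCC[C@H](Cc1c(OCOC)c(OC)cc(OCOC)c1C1OCCO1)O | intermediate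
16 | (2R)-1-[2-(1,3-dioxolan-2-yl)-5-methoxy-3,6-bis(methoxymethoxy)phenyl]tridecan-2-yl acetate | CCCCCCCCCCC[C@H](Cc1c(OCOC)c(OC)cc(OCOC)c1C1OCCO1)OC(C)=O | intermediate
17 | (2R)-1-(2-formyl-3,6-dihydroxy-5-methoxyphenyl)tridecan-2-yl acetate | CCCCCCCCCCC[C@H](Cc1c(O)c(OC)cc(O)c1C=O)OC(C)=O | target

**Step count and risks**

Total step count: 8
Longest linear sequence: 7 steps (steps 1–4 and 6–8); step 5 is a one-step branch.

Steps most likely to fail:

Step 6. The lithiated ester may remove an acidic ArCH2–B proton instead of adding to boron, the boronate may rearrange too slowly, or the organolithium may lose configurational integrity before capture, which would lower the enantiomeric purity. The fallback sets out from 5: bromine–lithium exchange as in step 4 gives aryllithium 6, and BF3·OEt2-promoted opening of purchased (R)-2-undecyloxirane (CCCCCCCCCCC[C@@H]1CO1) at its terminal carbon in THF at −78 °C should give alcohol 15, where the route is rejoined. In this variant the aryl–CH2 bond is made instead and the stereocentre is taken unchanged from the epoxide.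

Step 1. The persulfate oxidation may stop at low conversion or over-oxidise the electron-rich product to dark polymeric material. The fallback sets out from 1: Teuber oxidation with Fremy's salt in buffered aqueous acetone should oxidise the phenol at the free para position to 3-bromo-2-formyl-5-methoxy-1,4-benzoquinone F1, which is reduced in the same flask with aqueous sodium dithionite to hydroquinone 3, where the route is rejoined.

Step 4. The 1,2-shift of the hindered aryl group in the boronate may be incomplete, so that protonation on work-up returns the debrominated arene, or the benzylic boronic ester may lose boron on silica. The fallback sets out from 5: Suzuki–Miyaura coupling with bis(pinacolato)diborylmethane (Pd(0) with tri-tert-butylphosphine, aqueous KOH, dioxane, rt to 50 °C) should transfer one borylmethyl group and give 8 directly, where the route is rejoined.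

**Further compounds**

F1 | step 1 | 3-bromo-2-formyl-5-methoxy-1,4-benzoquinone | O=CC1=C(Br)C(=O)C(OC)=CC1=O
F0 | step 4 | none | none
F0 | step 6 | none | none
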